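The numbers in the tables were computed on assumed constants.

**One ratio.** The zeta run was charged with 4.00 times the nucleophile of the eta run, at equal electrophile and free base. By 5.00 min its exposure, defined as the natural logarithm of charge over electrophile left, is 3.58 times larger. So at 0.50 mM of electrophile, exposure per equivalent of nucleophile is roughly the same in these two runs, and it is the number to carry. It is tied to that charge: the delta run, at 0.25 mM of electrophile, reads 0.805 per equivalent at 5.00 min.

| flask | electrophile | nucleophile | free base | remark | time |
|---|---|---|---|---|---|
| eta | 0.50 mM | 0.40 equiv (fed, over 1.0 min) | 1.5 equiv | run made earlier |  |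
| zeta | 0.50 mM | 1.6 equiv (fed, over 1.0 min) | 1.5 equiv | run made earlier |  |
| delta | 0.25 mM | 0.80 equiv (fed, over 1.0 min) | 1.5 equiv | run made earlier |  |
| flask | 0.50 mM | 0.800 equiv (fed, over 1.0 min) | 1.50 equiv |  | 8.0 min |

| run | time / min | electrophile / % | target / % |
|---|---|---|---|
| eta | 0.667 | 95.9 | 1.7 |
| eta | 1.33 | 85.3 | 5.4 |
| eta | 2.00 | 77.0 | 5.9 |
| eta | 3.00 | 69.1 | 5.6 |
| eta | 4.00 | 61.4 | 4.5 |
| eta | 5.00 | 59.1 | 3.7 |
| zeta | 0.417 | 93.9 | 4.0 |
| zeta | 0.667 | 85.9 | 8.5 |
| zeta | 0.833 | 78.6 | 11.1 |
| zeta | 1.33 | 57.4 | 15.9 |
| zeta | 2.00 | 40.6 | 15.3 |
| zeta | 3.00 | 27.3 | 11.9 |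
| zeta | 5.00 | 15.2 | 8.3 |
| delta | 0.417 | 98.4 | 0.9 |
| delta | 0.667 | 96.4 | 3.4 |
| delta | 1.33 | 85.9 | 8.2 |
| delta | 2.50 | 70.0 | 10.3 |
| delta | 5.00 | 52.5 | 9.2 |

(scatter of a reading: 0.5 percentage points)

- percentages count the electrophile that a species holds: one side product counts as two
- the analysis behind the earlier runs scatters by 0.5 percentage points, standard deviation
- steps thought possible: electrophile + target -> side product; electrophile + nucleophile -> acid set free + target; nucleophile + acid set free <-> protonated nucleophile; nucleophile + target -> over-reaction product; acid set free + free base <-> salt of the base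
- the earlier runs do not show how much of nucleophile is bound; that part of a forecast is a guess

* part of the electrophile that has reacted at 8.0 min
* share of the unused nucleophile that is free and not bound as protonated nucleophile, at 8.0 min

**The bracket.** At 5.00 min the exposure per equivalent reads 1.18 in zeta and 1.31 in eta. The smaller value, with the loss stopped there, gives a first rough floor for the flask of 61.0% reacted. But the eta run is still losing electrophile, and its pace, assumed to hold up to 8.0 min, adds 0.286 per equivalent if read over its last interval and 0.586 if read over its last two. The smaller start with the smaller addition gives 1.46 per equivalent, an estimated floor of 69.0%. The larger start with the larger addition gives 1.90, an estimated ceiling of 78.1%. Their middle is 1.68, the exposure per equivalent at the asked time, which puts this reckoning for the flask at 74.0%.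

**The forecast.** It says 76% reacted, inside the bracket and above this reckoning. It puts the free share at 75%, with the remark “The free share is a guess”.

**The flask.** It gives 73.2% reacted and 30.6% free.

    electrophile + target → side product (k = 38.5 M⁻¹ s⁻¹)
    electrophile + nucleophile → acid set free + target (k = 15.2 M⁻¹ s⁻¹)
    nucleophile + acid set free ⇌ protonated nucleophile, settled at all times (K = 2.20 × 10⁶ M⁻¹)
    nucleophile + target → over-reaction product (k = 26.4 M⁻¹ s⁻¹)
    acid set free + free base ⇌ salt of the base, settled at all times (K = 1.82 × 10⁵ M⁻¹)

**Exposure again.** Free nucleophile stands at 11% of its charge at the end, less than free base at 84%. The flask's exposure per equivalent comes to 1.65, against 1.68 carried. For a neighbouring flask charged with 0.320 equiv of nucleophile, the carried value gives 41.6% reacted, and that flask stands at 42.6%.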